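**Plan**
- Retrosynthetic cuts, in order: the two phenolic O–Si bonds; the C2–aryl bond of the oxolane (numbered O1, C2 aryl, C3 CH2O-ester, C4 benzyl, C5), giving an arylzinc and a C2 acetal; the ester C–O bond; the O1–C2 acetal bond; the C4–CH2Ar bond; the C3–C2 bond.
- Enabling feature: C2 is the one ring carbon bonded to ring oxygen O1 and to the arene, so it is a masked oxocarbenium carbon (C2=O1+). The C3 CH2O-acyl and C4 benzyl groups lie on the same face of the oxolane, and the ester C=O can bridge to C2 from that face, so an aryl nucleophile has to enter trans to both.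
- Forward: a menthol-derived butenolide takes a 1,3-dioxolan-2-yl radical at its β-carbon (future C3; the dioxolane carbon is future C2) and the vanillyl group at its α-carbon (future C4). LiAlH4 opens the lactone acetal to a 1,4-diol, acidic methanol closes the oxolane (O1–C2) as a methyl acetal, then acylation, C2 arylation and desilylation follow.
- Stereochemistry: the (5R) acetal carbon of the butenolide fixes the β-carbon (anti addition), which fixes the α-carbon (anti alkylation). Re-closing the ring through the dioxolane carbon turns this trans pair into the 3,4-cis pair (3R,4R). C2 (S) is set in the key step.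

Key step: step 10

Assumption: butenolide 7, the crystalline 5-alkoxybutenolide derived from (−)-menthol, is taken as a purchasable chiral building block; it is otherwise made from furfural by photo-oxygenation and acetalisation with (−)-menthol.

Abbreviations: TIPS = tri(propan-2-yl)silyl; menthyl = (1R,2S,5R)-5-methyl-2-(propan-2-yl)cyclohexyl.

**Step 1**
Reactants: 1 vanillin
Product: 2 3-methoxy-4-(TIPS-oxy)benzaldehyde
Conditions: TIPSCl, imidazole, DMF, 23 °C
Reagents that add atoms: chlorotri(propan-2-yl)silane, CC(C)[Si](Cl)(C(C)C)C(C)C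
Why: Imidazole-promoted silylation of the phenol; the TIPS aryl ether should survive amide base, LiAlH4, acidic methanol and Me3SiBr and is removed at the end by fluoride.

**Step 2**
Reactants: 2 3-methoxy-4-(TIPS-oxy)benzaldehyde
Product: 3 [3-methoxy-4-(TIPS-oxy)phenyl]methanol
Conditions: NaBH4, MeOH/THF, 0 °C
Reagents that add atoms: none
Why: Borohydride reduction of an aryl aldehyde to the benzylic alcohol; the silyl ether is inert at 0 °C.

**Step 3**
Reactants: 3 [3-methoxy-4-(TIPS-oxy)phenyl]methanol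
Product: 4 [4-(bromomethyl)-2-methoxyphenoxy]tri(propan-2-yl)silane
Conditions: PBr3, Et2O, 0 °C; used at once
Reagents that add atoms: phosphorus tribromide, BrP(Br)Br
Why: Bromination of a primary benzylic alcohol through its bromophosphite ester (SN2 displacement by bromide).

**Step 4**
Reactants: 5 4-bromo-2-methoxyphenol
Product: 6 (4-bromo-2-methoxyphenoxy)tri(propan-2-yl)silane
Conditions: TIPSCl, imidazole, DMF, 23 °C
Reagents that add atoms: chlorotri(propan-2-yl)silane, CC(C)[Si](Cl)(C(C)C)C(C)C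
Why: Phenol silylation; the bromine para to the silyloxy group fixes the position of the later carbon–metal bond, so the regiochemistry of the aryl unit is not in question.

**Step 5**
Reactants: 7 (5R)-5-(menthyloxy)furan-2(5H)-one; 8 1,3-dioxolane
Product: 9 (4S,5R)-4-(1,3-dioxolan-2-yl)-5-(menthyloxy)oxolan-2-one
Conditions: Ph2CO (10 mol %), hν (350 nm, Pyrex), degassed neat 8, 10 °C
Reagents that add atoms: none
Why: Benzophenone-sensitised Giese-type radical conjugate addition: triplet Ph2CO abstracts H from C2 of the dioxolane, and the nucleophilic dioxolan-2-yl radical adds to the β-carbon of the butenolide anti to the C5 menthyloxy group, which sets C4 trans to C5; the chain is carried by H abstraction from 8.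

**Step 6**
Reactants: 9 (4S,5R)-4-(1,3-dioxolan-2-yl)-5-(menthyloxy)oxolan-2-one; 4 [4-(bromomethyl)-2-methoxyphenoxy]tri(propan-2-yl)silane
Product: 10 (3R,4S,5R)-4-(1,3-dioxolan-2-yl)-3-{[3-methoxy-4-(TIPS-oxy)phenyl]methyl}-5-(menthyloxy)oxolan-2-one
Conditions: LiN(i-Pr)2, THF, −78 °C; then 4, DMPU, −78 → −40 °C
Reagents that add atoms: none
Why: Alkylation of the γ-butyrolactone lithium enolate with a benzylic bromide; the electrophile enters anti to the C4 dioxolanyl group, which sets C3 trans to C4.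

**Step 7**
Reactants: 10 (3R,4S,5R)-4-(1,3-dioxolan-2-yl)-3-{[3-methoxy-4-(TIPS-oxy)phenyl]methyl}-5-(menthyloxy)oxolan-2-one
Product: 11 (2R,3R)-2-(1,3-dioxolan-2-yl)-3-{[3-methoxy-4-(TIPS-oxy)phenyl]methyl}butane-1,4-diol
Conditions: LiAlH4, THF, 0 °C; aqueous NaOH work-up
Reagents that add atoms: none
Why: Hydride reduction of the lactone carbonyl to CH2OH; the released menthyl hemiacetal collapses to the aldehyde, which is reduced to the second CH2OH with loss of menthol, while the dioxolane, the silyl ether and both stereocentres are untouched.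

**Step 8**
Reactants: 11 (2R,3R)-2-(1,3-dioxolan-2-yl)-3-{[3-methoxy-4-(TIPS-oxy)phenyl]methyl}butane-1,4-diol
Product: 12 [(3R,4R)-2-methoxy-4-{[3-methoxy-4-(TIPS-oxy)phenyl]methyl}oxolan-3-yl]methanol (both C2 epimers)
Conditions: camphorsulfonic acid (10 mol %), MeOH, 23 °C; Et3N quench
Reagents that add atoms: methanol, CO
Why: Acid-catalysed transacetalisation (Fischer-type glycosidation): the dioxolane opens to an oxocarbenium ion that only the C4 hydroxyl can capture (5-exo; the C1 hydroxyl would give an oxetane), and methanol exchange gives the methyl acetal; C3 and C4 are not touched, so the trans lactone pair appears as the 3,4-cis oxolane pair.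

**Step 9**
Reactants: 12 [(3R,4R)-2-methoxy-4-{[3-methoxy-4-(TIPS-oxy)phenyl]methyl}oxolan-3-yl]methanol; 13 3-methylbutanoyl chloride
Product: 14 [(3R,4R)-2-methoxy-4-{[3-methoxy-4-(TIPS-oxy)phenyl]methyl}oxolan-3-yl]methyl 3-methylbutanoate (both C2 epimers)
Conditions: pyridine, DMAP (5 mol %), CH2Cl2, 0 °C
Reagents that add atoms: none
Why: Acylation of the only free hydroxyl with an acid chloride; the ester of the target is installed here and then serves as the face-directing group of the key step.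

**Step 10**
Reactants: 14 [(3R,4R)-2-methoxy-4-{[3-methoxy-4-(TIPS-oxy)phenyl]methyl}oxolan-3-yl]methyl 3-methylbutanoate; 6 (4-bromo-2-methoxyphenoxy)tri(propan-2-yl)silane
Product: 18 [(2S,3R,4R)-2-[3-methoxy-4-(TIPS-oxy)phenyl]-4-{[3-methoxy-4-(TIPS-oxy)phenyl]methyl}oxolan-3-yl]methyl 3-methylbutanoate, via aryllithium 15 (not isolated), via arylzinc bromide 16 (not isolated), via 2-bromooxolane 17 (not isolated)
Conditions: (a) 6, n-BuLi, THF, −78 °C; ZnBr2, −78 → 0 °C; (b) 14, Me3SiBr, CH2Cl2, −40 → 0 °C, evaporate; (c) 16 added to 17, toluene/THF, −40 → 23 °C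
Reagents that add atoms: none
Why: Me3SiBr exchanges the anomeric methoxy group for bromide, and the α-bromo ether 17 ionises (helped by the Lewis-acidic zinc species) to the oxolane oxocarbenium ion C2=O1+, which the arylzinc bromide 16 captures at C2 with transfer of its ipso carbon. The closest known reaction type is the catalyst-free C-arylation of glycosyl bromides by arylzinc reagents under acyloxy participation, which gives 1,2-trans C-aryl glycosides. No ring of the product is closed in this step; only a transient six-membered 1,3-dioxan-2-ylium bridge can form, by 6-exo attack of the isovalerate carbonyl oxygen on C2 from the face that carries the C3 and C4 substituents. The new stereocentre C2 is controlled by C3 and C4: the CH2O-acyl group (with its bridge) and the benzyl group shield the same face, so the aryl should enter anti to both and C2 becomes S (2,3-trans and 2,4-trans); both C2 epimers of 14 converge on the same cation. The step needs facial selectivity at C2, reaction at the α-bromo ether in preference to the ester, and C-arylation faster than loss of H-3 or attack of the C4 benzyl arene on C2; the cis C3/C4 pair, the ester-tolerant but strongly nucleophilic organozinc with zinc fixed para to the silyloxy group, and the low temperature should secure these.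

**Step 11**
Reactants: 18 [(2S,3R,4R)-2-[3-methoxy-4-(TIPS-oxy)phenyl]-4-{[3-methoxy-4-(TIPS-oxy)phenyl]methyl}oxolan-3-yl]methyl 3-methylbutanoate
Product: 19 (+)-9'-isovaleroxylariciresinol, [(2S,3R,4R)-2-(4-hydroxy-3-methoxyphenyl)-4-[(4-hydroxy-3-methoxyphenyl)methyl]oxolan-3-yl]methyl 3-methylbutanoate
Conditions: Bu4NF, AcOH (1:1), THF, 0 °C
Reagents that add atoms: none
Why: Fluoride cleavage of both aryl silyl ethers; the acetic acid buffer keeps the phenols protonated, so the alkyl ester and the benzylic C2–O1 bond should not be touched.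

**Compound list**
1 | vanillin (4-hydroxy-3-methoxybenzaldehyde) | COc1cc(C=O)ccc1O | starting material
2 | 3-methoxy-4-(TIPS-oxy)benzaldehyde | COc1cc(C=O)ccc1O[Si](C(C)C)(C(C)C)C(C)C | intermediate
3 | [3-methoxy-4-(TIPS-oxy)phenyl]methanol | COc1cc(CO)ccc1O[Si](C(C)C)(C(C)C)C(C)C | intermediate
4 | [4-(bromomethyl)-2-methoxyphenoxy]tri(propan-2-yl)silane | COc1cc(CBr)ccc1O[Si](C(C)C)(C(C)C)C(C)C | intermediate
5 | 4-bromo-2-methoxyphenol | COc1cc(Br)ccc1O | starting material
6 | (4-bromo-2-methoxyphenoxy)tri(propan-2-yl)silane | COc1cc(Br)ccc1O[Si](C(C)C)(C(C)C)C(C)C | intermediate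
7 | (5R)-5-{[(1R,2S,5R)-5-methyl-2-(propan-2-yl)cyclohexyl]oxy}furan-2(5H)-one | O=C1C=C[C@H](O[C@@H]2C[C@H](C)CC[C@H]2C(C)C)O1 | starting material
8 | 1,3-dioxolane | C1COCO1 | starting material
9 | (4S,5R)-4-(1,3-dioxolan-2-yl)-5-(menthyloxy)oxolan-2-one (4,5-trans) | O=C1C[C@@H](C2OCCO2)[C@H](O[C@@H]3C[C@H](C)CC[C@H]3C(C)C)O1 | intermediate
10 | (3R,4S,5R)-4-(1,3-dioxolan-2-yl)-3-{[3-methoxy-4-(TIPS-oxy)phenyl]methyl}-5-(menthyloxy)oxolan-2-one (3,4-trans, 4,5-trans) | O=C1[C@H](Cc2ccc(O[Si](C(C)C)(C(C)C)C(C)C)c(OC)c2)[C@@H](C3OCCO3)[C@H](O[C@@H]4C[C@H](C)CC[C@H]4C(C)C)O1 | intermediate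
11 | (2R,3R)-2-(1,3-dioxolan-2-yl)-3-{[3-methoxy-4-(TIPS-oxy)phenyl]methyl}butane-1,4-diol | OC[C@H](Cc1ccc(O[Si](C(C)C)(C(C)C)C(C)C)c(OC)c1)[C@H](CO)C2OCCO2 | intermediate
12 | [(3R,4R)-2-methoxy-4-{[3-methoxy-4-(TIPS-oxy)phenyl]methyl}oxolan-3-yl]methanol (3,4-cis; both C2 epimers) | COc1cc(C[C@H]2COC(OC)[C@H]2CO)ccc1O[Si](C(C)C)(C(C)C)C(C)C | intermediate
13 | 3-methylbutanoyl chloride | CC(C)CC(=O)Cl | starting material
14 | [(3R,4R)-2-methoxy-4-{[3-methoxy-4-(TIPS-oxy)phenyl]methyl}oxolan-3-yl]methyl 3-methylbutanoate (both C2 epimers) | COc1cc(C[C@H]2COC(OC)[C@H]2COC(=O)CC(C)C)ccc1O[Si](C(C)C)(C(C)C)C(C)C | intermediate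
15 | [3-methoxy-4-(TIPS-oxy)phenyl]lithium | [Li]c1ccc(O[Si](C(C)C)(C(C)C)C(C)C)c(OC)c1 | intermediate
16 | bromo[3-methoxy-4-(TIPS-oxy)phenyl]zinc | Br[Zn]c1ccc(O[Si](C(C)C)(C(C)C)C(C)C)c(OC)c1 | intermediate
17 | [(3R,4R)-2-bromo-4-{[3-methoxy-4-(TIPS-oxy)phenyl]methyl}oxolan-3-yl]methyl 3-methylbutanoate | COc1cc(C[C@H]2COC(Br)[C@H]2COC(=O)CC(C)C)ccc1O[Si](C(C)C)(C(C)C)C(C)C | intermediate
18 | [(2S,3R,4R)-2-[3-methoxy-4-(TIPS-oxy)phenyl]-4-{[3-methoxy-4-(TIPS-oxy)phenyl]methyl}oxolan-3-yl]methyl 3-methylbutanoate | COc1cc(C[C@H]2CO[C@H](c3ccc(O[Si](C(C)C)(C(C)C)C(C)C)c(OC)c3)[C@H]2COC(=O)CC(C)C)ccc1O[Si](C(C)C)(C(C)C)C(C)C | intermediate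
19 | (+)-9'-isovaleroxylariciresinol, [(2S,3R,4R)-2-(4-hydroxy-3-methoxyphenyl)-4-[(4-hydroxy-3-methoxyphenyl)methyl]oxolan-3-yl]methyl 3-methylbutanoate | COc1cc(C[C@H]2CO[C@H](c3ccc(O)c(OC)c3)[C@H]2COC(=O)CC(C)C)ccc1O | target

**Step count and risks**
Total steps: 11. Longest linear sequence: 9 (steps 1, 2, 3, 6, 7, 8, 9, 10, 11).

Step 10 is the most exposed. The cation at C2 may lose the C3 proton to give a 4,5-dihydrofuran, may be attacked by the arene of the C4 benzyl group, or may take up the aryl on the wrong face. The fallback replaces the substitution at an acetal carbon by carbonyl addition followed by a thermodynamically controlled ring closure. It sets out from 12: aqueous acetic acid in THF should hydrolyse the methyl acetal to (3R,4R)-3-(hydroxymethyl)-4-{[3-methoxy-4-(TIPS-oxy)phenyl]methyl}oxolan-2-ol F1. An excess of aryllithium 15 (from 6 and n-BuLi, THF, −78 → 0 °C) should add to its open hydroxy aldehyde form to give (2R,3R)-2-{hydroxy[3-methoxy-4-(TIPS-oxy)phenyl]methyl}-3-{[3-methoxy-4-(TIPS-oxy)phenyl]methyl}butane-1,4-diol F2 as a mixture at the carbinol carbon. Catalytic camphorsulfonic acid in CH2Cl2 at 0 °C should ionise the benzylic alcohol; 5-exo capture by the C4 hydroxymethyl oxygen is the only five-membered mode and should give the 2,3-trans alcohol [(2S,3R,4R)-2-[3-methoxy-4-(TIPS-oxy)phenyl]-4-{[3-methoxy-4-(TIPS-oxy)phenyl]methyl}oxolan-3-yl]methanol F3. Acylation with 13 and pyridine returns to the route at 18.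

Step 5 is second. Hydrogen abstraction may occur at C4 of the dioxolane or at the menthyl acetal C–H, the butenolide may photodimerise, and facial selectivity may be incomplete. The fallback is a polar tandem conjugate addition and alkylation that sets out from 7. Lithiated bis(phenylsulfanyl)methane (n-BuLi, THF, −78 °C) should add 1,4 anti to the menthyloxy group, and the enolate is trapped with bromide 4 (DMPU) to give (3R,4R,5R)-4-[bis(phenylsulfanyl)methyl]-3-{[3-methoxy-4-(TIPS-oxy)phenyl]methyl}-5-(menthyloxy)oxolan-2-one F4. LiAlH4 should reduce it to (2R,3R)-2-[bis(phenylsulfanyl)methyl]-3-{[3-methoxy-4-(TIPS-oxy)phenyl]methyl}butane-1,4-diol F5. HgCl2 and CaCO3 in methanol should unmask the thioacetal as a thionium ion, which the C4 hydroxyl and then methanol capture, so that the route is rejoined at 12.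

Step 6 is third. The electron-rich benzylic bromide 4 may ionise and self-condense before C-alkylation, proton transfer may lead to double alkylation, and the 3,4-trans selectivity may erode. The fallback avoids the bromide and sets out from 9 and aldehyde 2. Aldol addition of the lithium enolate of 9 to 2 should give (3S,4S,5R)-4-(1,3-dioxolan-2-yl)-3-{hydroxy[3-methoxy-4-(TIPS-oxy)phenyl]methyl}-5-(menthyloxy)oxolan-2-one F6 as a mixture at the carbinol carbon. Mesylation (MsCl, Et3N) and elimination with DBU should give (3E,4S,5R)-4-(1,3-dioxolan-2-yl)-3-{[3-methoxy-4-(TIPS-oxy)phenyl]methylidene}-5-(menthyloxy)oxolan-2-one F7. Hydrogenation (H2, Pd/C, EtOAc) should deliver hydrogen anti to the dioxolanyl group and give the 3,4-cis lactone (3S,4S,5R)-4-(1,3-dioxolan-2-yl)-3-{[3-methoxy-4-(TIPS-oxy)phenyl]methyl}-5-(menthyloxy)oxolan-2-one F8. Equilibration with catalytic KOt-Bu in THF/t-BuOH should then give the more stable trans lactone, so that the route is rejoined at 10.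

**Further compounds**
F1 | step 10 | (3R,4R)-3-(hydroxymethyl)-4-{[3-methoxy-4-(TIPS-oxy)phenyl]methyl}oxolan-2-ol (both C2 epimers) | COc1cc(C[C@H]2COC(O)[C@H]2CO)ccc1O[Si](C(C)C)(C(C)C)C(C)C
F2 | step 10 | (2R,3R)-2-{hydroxy[3-methoxy-4-(TIPS-oxy)phenyl]methyl}-3-{[3-methoxy-4-(TIPS-oxy)phenyl]methyl}butane-1,4-diol (both carbinol epimers) | COc1cc(C[C@@H](CO)[C@H](CO)C(O)c2ccc(O[Si](C(C)C)(C(C)C)C(C)C)c(OC)c2)ccc1O[Si](C(C)C)(C(C)C)C(C)C
F3 | step 10 | [(2S,3R,4R)-2-[3-methoxy-4-(TIPS-oxy)phenyl]-4-{[3-methoxy-4-(TIPS-oxy)phenyl]methyl}oxolan-3-yl]methanol | COc1cc(C[C@H]2CO[C@H](c3ccc(O[Si](C(C)C)(C(C)C)C(C)C)c(OC)c3)[C@H]2CO)ccc1O[Si](C(C)C)(C(C)C)C(C)C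
F4 | step 5 | (3R,4R,5R)-4-[bis(phenylsulfanyl)methyl]-3-{[3-methoxy-4-(TIPS-oxy)phenyl]methyl}-5-(menthyloxy)oxolan-2-one (3,4-trans, 4,5-trans) | O=C1[C@H](Cc2ccc(O[Si](C(C)C)(C(C)C)C(C)C)c(OC)c2)[C@@H](C(Sc3ccccc3)Sc3ccccc3)[C@H](O[C@@H]4C[C@H](C)CC[C@H]4C(C)C)O1
F5 | step 5 | (2R,3R)-2-[bis(phenylsulfanyl)methyl]-3-{[3-methoxy-4-(TIPS-oxy)phenyl]methyl}butane-1,4-diol | OC[C@H](Cc1ccc(O[Si](C(C)C)(C(C)C)C(C)C)c(OC)c1)[C@H](CO)C(Sc1ccccc1)Sc1ccccc1
F6 | step 6 | (3S,4S,5R)-4-(1,3-dioxolan-2-yl)-3-{hydroxy[3-methoxy-4-(TIPS-oxy)phenyl]methyl}-5-(menthyloxy)oxolan-2-one (3,4-trans; both carbinol epimers) | O=C1[C@H](C(O)c2ccc(O[Si](C(C)C)(C(C)C)C(C)C)c(OC)c2)[C@@H](C3OCCO3)[C@H](O[C@@H]4C[C@H](C)CC[C@H]4C(C)C)O1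
F7 | step 6 | (3E,4S,5R)-4-(1,3-dioxolan-2-yl)-3-{[3-methoxy-4-(TIPS-oxy)phenyl]methylidene}-5-(menthyloxy)oxolan-2-one | O=C1/C(=C/c2ccc(O[Si](C(C)C)(C(C)C)C(C)C)c(OC)c2)[C@@H](C3OCCO3)[C@H](O[C@@H]4C[C@H](C)CC[C@H]4C(C)C)O1
F8 | step 6 | (3S,4S,5R)-4-(1,3-dioxolan-2-yl)-3-{[3-methoxy-4-(TIPS-oxy)phenyl]methyl}-5-(menthyloxy)oxolan-2-one (3,4-cis) | O=C1[C@@H](Cc2ccc(O[Si](C(C)C)(C(C)C)C(C)C)c(OC)c2)[C@@H](C3OCCO3)[C@H](O[C@@H]4C[C@H](C)CC[C@H]4C(C)C)O1
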